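(All constants were set for the occasion; the flask was simulated.)

Free catalyst and catalyst intermediate together keep the catalyst charge through every step.

    substrate + free catalyst → catalyst intermediate (k1 = 17 L mol⁻¹ s⁻¹)
    catalyst intermediate → free catalyst + target (k2 = 4.1 s⁻¹)
    free catalyst + target → free catalyst + over-reaction product (k3 = 2.6 L mol⁻¹ s⁻¹)

common to all: free catalyst 0.14 mM

| flask | substrate | remark | time |
|---|---|---|---|
| winter | 27 mM | a single well-mixed tank run continuously and read at steady state, 40 min in it on average |  |
| dawn | 27 mM (fed, over 32.0 min) | all but substrate at the start; substrate goes in evenly over 32.0 min, the run ends at 40 min | 40 min |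
| midnight | 27 mM | everything together in a closed stirred flask, run for 40 min | 40 min |

- the set-up with the highest amount of target at the outlet or at the end, in percent of the substrate put in ("none" if the first two lie within 2 percentage points) (winter / dawn / midnight / none)
- amount of target at the outlet or at the end, in percent of the substrate put in, winter
- amount of target at the outlet or at the end, in percent of the substrate put in, dawn
- amount of target at the outlet or at the end, in percent of the substrate put in, midnight

- the stated concentrations are those of everything mixed, before any reaction; amounts are the same in each set-up
- the feed brings no volume worth counting
- run time (dawn): 40 min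

We need two times. The ratio of step 2's constant to step 1's, 241 mM, is more than the substrate charge of 27 mM, so we take free catalyst as the resting state, near its charge. Both consuming steps are then pseudo-first-order: substrate with a = 0.143 min⁻¹, target with b = 0.0218 min⁻¹. A portion of substrate of age θ, counted from its entry, has then given the target fraction Y(θ) = a/(a−b)·(e^(−bθ) − e^(−aθ)). This curve tops at the peak time t_p = ln(a/b)/(a−b) = 15.5 min, our first time.

The second is the mean age of the substrate at reading: 40 min in midnight, but 24.0 min in dawn, whose feed is even. Their ratios to t_p are 2.58 and 1.55, both past the peak, so we expect dawn, the younger flask, to stand higher than midnight. Y gives 48.9% for midnight and, read at the mean age, 66.1% for dawn. Winter has the same mean age, 40 min, but a spread of ages, and the tank balance aτ/((1+aτ)(1+bτ)), with τ that mean, gives 45.4%. We commit to dawn.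

The forecast, holding that “the catalyst stays mostly free”, named dawn with 45.7% for winter, 63.5% for dawn and 49.7% for midnight; its dawn is lower than ours, and its midnight is higher.

The simulation gives dawn, with 45.7% for winter, 63.5% for dawn and 49.7% for midnight. In midnight, target was made 7.00 times faster than it was used at 5.22 min, but at 0.0489 of its use at 40.0 min, each step taken net. Our t_p is later than the first of these times and earlier than the second, so in midnight that is the stretch to watch.

Take midnight with 0.084 mM of free catalyst: t_p stretches to 25.9 min, the ratio at 40 min is 1.54, and Y gives 66.1%. The computed flask holds 66.8%.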